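The rate constants are invented; no experiment stands behind them.

The run time, 80 min, is the same for three stirred flasks that differ in the substrate charged.

in all of them: reagent 0.760 M; free catalyst 20 mM; time 80 min
- dusk: substrate 0.20 M
- summer: substrate 0.40 M
- midnight: substrate 0.80 M

    2 free catalyst → spent catalyst (k1 = 0.025 /M/s)
    substrate + free catalyst → catalyst intermediate A (k2 = 0.034 /M/s)
    catalyst intermediate C ⇌ catalyst intermediate D (K3 = 0.84, k3 = 0.0051 /s)
    catalyst intermediate D → free catalyst + target (k4 = 0.044 /s)
    catalyst intermediate B → by-product + catalyst intermediate C (k5 = 0.023 /s)
    reagent + catalyst intermediate A ⇌ catalyst intermediate B (K6 = 1.3 /M, k6 = 0.087 /M/s)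

- for a step with 2 of a species take k times the square, and two of it per event
- "hardly changes" means that all values lie within two and a half points (for a concentration: within two and a half percent of the largest)
- run time (dusk): 80 min

- amount of target at the end, in percent of the substrate charged for dusk, summer, midnight, in this order
- the shape of the row from first to last (rises all the way / rises, then falls / falls all the way / falls, then rises / hardly changes)

Each catalyst passes through five forms in turn, so the rate is c(catalyst in the round) divided by the time one pass takes. At dusk, free catalyst waits 147 s for substrate. Catalyst intermediate A stays 59.1 s, returns from catalyst intermediate B counted. Catalyst intermediates B, C and D together take 289 s, whatever the charge. The sum is the round time, the average time of one full pass of a catalyst at the current levels: 496 s at dusk, 422 s at summer and 385 s at midnight.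

So the start rate, meaning here the rate of a filled round at the charged levels, is first order in catalyst and nearly zero order in substrate: a factor 4.00 in substrate buys a factor 1.29 in rate, from 2.42 mM/min at dusk to 3.11 mM/min at midnight. Start rate times run time, over the charge, gives 96.9%, 56.9% and 31.1%.

This reckoning counts two things that slow the rate. Free catalyst pairs off into spent catalyst, and its start share of the round is 29.6% at dusk but 9.58% at midnight. Held over the run, that level removes 42.3% of the catalyst at dusk and 4.37% at midnight. Falling substrate also lengthens the round: by a factor 1.29 at dusk with substrate halved, and by 1.03 at midnight with a quarter gone. This reckoning holds reagent at its charge. Multiplied, with summer's substrate halved too, the end rates are 0.445, 0.728 and 0.927 of the start rates. The mean of start and end gives this reckoning's row: 70.0%, 49.1%, 30.0%.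

The forecast reads 59%, 45%, 27.5%, lower than this reckoning at dusk. Its shape is falls all the way, and of that it says “Target rises in molarity, but percent yield falls”.

The simulation gives 59.8%, 45.3%, 27.8%: falls all the way, as the forecast has it. At its starting 385 s a round, with the whole catalyst charge working, midnight asks 257 min for its charge and has 80 min; the time given is the main reason for its 27.8%, since ten times as long gives 94.8%. With that time the row reads 97.1%, 98.1%, 94.8%, no longer falling all the way. Dusk asks 82.6 min at its start rate, yet gives 59.8%: without the pairing of free catalyst it reaches 73.2%, and with ten times the time 97.1%.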